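The daucane core is cut at C1–C5 and C7–C8 (daucane numbering: C1 quaternary fusion carbon, C4 isopropyl carbinol, C5 fusion CH, C6 ester carbon, C8 methylene-bearing carbon, C9 carbinol). Oxygenated C6 with its neighbours C5 and C7 becomes an oxyallyl cation, and C1=C10–C9=C8 a diene held to it by C2–C3–C4. One intramolecular (4+3) cycloaddition of an acyclic chloromethyl ketone thus closes the cyclopentane (C1–C5) and the cycloheptene (C1, C5–C10) together, creates quaternary C1 and the trans fusion under control of C4, and leaves the C6 ketone and a C9=C10 alkene as handles. The (4S,7E) precursor, with silylated carbinol and geometrically pure diene, derives from (S)-terpinen-4-ol.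

Key step: step 8

Conventions: bicyclic compounds carry daucane locants; β is the face of the C1 methyl group, α the opposite face. Acyclic intermediates carry their own chain locants.

Assumption: commercial (S)-(+)-terpinen-4-ol is used at the enantiomeric purity supplied (upgraded before step 1 if necessary), because C4 of the target is taken over from it unchanged and every other stereocentre is set relative to it.

Step 1
Reactants: 1 (S)-terpinen-4-ol
Product: 2 (S)-triethyl[(1-isopropyl-4-methylcyclohex-3-en-1-yl)oxy]silane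
Conditions: Et3SiOTf, 2,6-lutidine, CH2Cl2, 0 °C → rt
Reagents that add atoms: triethylsilyl trifluoromethanesulfonate, CC[Si](CC)(CC)OS(=O)(=O)C(F)(F)F
Why: Silyl triflate silylation under 2,6-lutidine is the standard way to protect a hindered tertiary alcohol, and the resulting ether tolerates the amide bases and organometallics ahead; the stereocentre is not touched.

Step 2
Reactants: 2 (S)-triethyl[(1-isopropyl-4-methylcyclohex-3-en-1-yl)oxy]silane
Product: 5 (S)-5-isopropyl-7,7-dimethoxy-5-(triethylsilyloxy)heptan-2-one, via ozonide 3 (not isolated), via keto aldehyde 4 (not isolated)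
Conditions: O3, CH2Cl2, −78 °C; PPh3, −78 °C → rt; then HC(OMe)3, CeCl3·7H2O (cat.), MeOH, rt
Reagents that add atoms: ozone, [O-][O+]=O; trimethyl orthoformate, COC(OC)OC
Why: Ozonolysis with reductive work-up cleaves the only C=C to keto aldehyde 4, and lanthanide-catalysed chemoselective acetalisation with trimethyl orthoformate masks only the aldehyde, under conditions too weakly acidic to cleave the tertiary silyl ether; the carbinol stereocentre is not involved.

Step 3
Reactants: 5 (S)-5-isopropyl-7,7-dimethoxy-5-(triethylsilyloxy)heptan-2-one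
Product: 7 (S)-triethyl[(3-isopropyl-1,1-dimethoxyhept-6-yn-3-yl)oxy]silane, via enol phosphate 6 (not isolated)
Conditions: LiN(iPr)2 (1.1 equiv), THF, −78 °C; ClP(O)(OEt)2, −78 °C → rt; then LiN(iPr)2 (2.3 equiv), THF, −78 °C → rt; H2O
Reagents that add atoms: none
Why: Kinetic deprotonation at the methyl group, O-phosphorylation and base-induced elimination of the enol phosphate (the enol phosphate route from methyl ketones to terminal alkynes) give the alkyne, the acetal and silyl ether being inert to amide base.

Step 4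
Reactants: 7 (S)-triethyl[(3-isopropyl-1,1-dimethoxyhept-6-yn-3-yl)oxy]silane; 8 trimethylaluminium; 9 vinyl bromide
Product: 11 (S,E)-triethyl[(3-isopropyl-1,1-dimethoxy-6-methylnona-6,8-dien-3-yl)oxy]silane, via alkenylalane 10 (not isolated)
Conditions: AlMe3, Cp2ZrCl2 (0.25 equiv), CH2Cl2, 0 °C → rt; excess AlMe3 evaporated; then vinyl bromide, Pd(PPh3)4 (5 mol%), ZnCl2 (1 equiv), THF, rt
Reagents that add atoms: trimethylaluminium (8), C[Al](C)C; vinyl bromide (9), C=CBr
Why: Zirconium-catalysed Negishi carboalumination adds methyl and aluminium syn across the alkyne with methyl on the internal carbon, and the Pd/Zn-catalysed Negishi coupling with vinyl bromide proceeds with retention, so the trisubstituted alkene is E (tether trans to vinyl) by mechanism rather than by separation of isomers.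

Step 5
Reactants: 11 (S,E)-triethyl[(3-isopropyl-1,1-dimethoxy-6-methylnona-6,8-dien-3-yl)oxy]silane
Product: 12 (S,E)-3-isopropyl-6-methyl-3-(triethylsilyloxy)nona-6,8-dienal
Conditions: PPTS (cat.), acetone/H2O (10:1), 45 °C
Reagents that add atoms: water, O
Why: Acid-catalysed acetal hydrolysis with pyridinium tosylate in wet acetone is mild enough to leave the tertiary triethylsilyl ether and the diene intact.

Step 6
Reactants: 12 (S,E)-3-isopropyl-6-methyl-3-(triethylsilyloxy)nona-6,8-dienal; 13 chloroiodomethane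
Product: 14 (4S,7E)-1-chloro-4-isopropyl-7-methyl-4-(triethylsilyloxy)deca-7,9-dien-2-ol (both C2 epimers)
Conditions: ICH2Cl, MeLi·LiBr, THF, −78 °C; AcOH, −78 °C
Reagents that add atoms: chloroiodomethane (13), ClCI
Why: Chloromethyllithium generated by iodine–lithium exchange in the presence of the aldehyde (Barbier-type carbenoid addition) adds to the carbonyl at −78 °C faster than it decomposes, and protonation before warming prevents closure to the epoxide; the new carbinol centre forms unselectively and is erased in step 7.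

Step 7
Reactants: 14 (4S,7E)-1-chloro-4-isopropyl-7-methyl-4-(triethylsilyloxy)deca-7,9-dien-2-ol
Product: 15 (4S,7E)-1-chloro-4-isopropyl-7-methyl-4-(triethylsilyloxy)deca-7,9-dien-2-one
Conditions: Dess–Martin periodinane, CH2Cl2, 0 °C → rt
Reagents that add atoms: none
Why: Dess–Martin oxidation converts the chlorohydrin to the chloromethyl ketone under near-neutral conditions that neither enolise the product nor touch the diene and the silyl ether.

Step 8
Reactants: 15 (4S,7E)-1-chloro-4-isopropyl-7-methyl-4-(triethylsilyloxy)deca-7,9-dien-2-one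
Product: 17 4α-isopropyl-1β-methyl-4β-(triethylsilyloxy)-5αH-bicyclo[5.3.0]dec-9-en-6-one (trans-fused), via oxyallyl cation 16 (not isolated)
Conditions: Et3N (3 equiv), LiClO4 (3 M in Et2O), 0.01 M in 15, rt
Reagents that add atoms: none
Why: Et3N, helped by Li+ coordination of the carbonyl, enolises 15 toward C5 and chloride leaves C7 to give the Z-configured oxyallyl cation 16 (C5–C6–C7), whose termini bond to C1 and C8 of the s-cis diene in a concerted, asynchronous process (or stepwise with C5–C1 first), forming C5–C1 and C7–C8 and leaving the C9=C10 alkene. The closest known reaction type is the base-mediated intramolecular (4+3) cycloaddition of α-chloroketone-derived oxyallyl cations with butadienes on a three-atom tether, which gives bicyclo[5.3.0]dec-9-en-6-ones. The cyclopentane (C1–C5) closes through C5–C1 in 5-exo fashion with respect to the C1=C10 alkene, and the seven-membered ring (C1, C5–C10) closes through C7–C8 in 7-endo fashion onto the allylic terminus C8. C5 is set by C4: allylic 1,3-strain in the Z-oxyallyl (reinforced by Li+ chelation between the enolate and ether oxygens) holds the C4–O bond in the cation plane with isopropyl on one face and the tether on the other, so the diene reaches only the C5 face that leaves C6 cis to the silyloxy group and H5 cis to isopropyl. C1 is set relative to C5 by the extended (chair-like) transition state, in which the E-diene carries the tether outside and the methyl inside, so that the methyl ends anti to H5 and the fusion is trans. The step therefore needs a single diene geometry, secured by the carbometalation of step 4, and ionisation faster than β-loss of silanolate from the same enolate, which the non-nucleophilic, strongly ionising LiClO4/Et2O medium, the weak amine base and high dilution favour.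

Step 9
Reactants: 17 4α-isopropyl-1β-methyl-4β-(triethylsilyloxy)-5αH-bicyclo[5.3.0]dec-9-en-6-one
Product: 18 4β-hydroxy-4α-isopropyl-1β-methyl-5αH-bicyclo[5.3.0]dec-9-en-6-one
Conditions: HF·pyridine, pyridine, THF, 0 °C → rt
Reagents that add atoms: none
Why: Fluoride cleavage of the Si–O bond under buffered, slightly acidic conditions removes the triethylsilyl group without exposing the resulting β-hydroxy ketone to base, which could cause retro-aldol opening or dehydration; no stereocentre is affected.

Step 10
Reactants: 18 4β-hydroxy-4α-isopropyl-1β-methyl-5αH-bicyclo[5.3.0]dec-9-en-6-one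
Product: 19 4α-isopropyl-1β-methyl-5αH-bicyclo[5.3.0]dec-9-ene-4β,6α-diol
Conditions: Me4NBH(OAc)3, AcOH/MeCN (1:1), −25 °C
Reagents that add atoms: none
Why: In this Evans–Saksena hydroxyl-directed reduction the C4 hydroxyl exchanges onto boron and delivers hydride intramolecularly to the β face of the C6 carbonyl, the face syn to the C4–O bond, giving the 6α-alcohol that an external hydride, hindered on that face by the C1 methyl, would not give.

Step 11
Reactants: 20 4-hydroxybenzoic acid
Product: 22 4-(triisopropylsilyloxy)benzoic acid, via bis-silyl derivative 21 (not isolated)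
Conditions: i-Pr3SiCl (2.2 equiv), imidazole, DMF, rt; then K2CO3, THF/MeOH/H2O, rt; 1 M HCl to pH 3
Reagents that add atoms: triisopropylsilyl chloride, CC(C)[Si](Cl)(C(C)C)C(C)C
Why: Imidazole-promoted silylation of both acidic OH groups followed by carbonate hydrolysis of the far more labile silyl ester leaves the phenol as an aryl silyl ether robust enough for the hydroboration, enolate and borohydride steps ahead.

Step 12
Reactants: 19 4α-isopropyl-1β-methyl-5αH-bicyclo[5.3.0]dec-9-ene-4β,6α-diol; 22 4-(triisopropylsilyloxy)benzoic acid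
Product: 23 4β-hydroxy-4α-isopropyl-1β-methyl-5αH-bicyclo[5.3.0]dec-9-en-6α-yl 4-(triisopropylsilyloxy)benzoate
Conditions: EDC·HCl, DMAP, CH2Cl2, rt → 40 °C
Reagents that add atoms: 4-(triisopropylsilyloxy)benzoic acid (22), O=C(O)c1ccc(O[Si](C(C)C)(C(C)C)C(C)C)cc1
Why: Steglich esterification (carbodiimide activation, DMAP acyl transfer) acylates the secondary C6 hydroxyl, the tertiary C4 hydroxyl being too hindered, and leaves the C6 configuration unchanged because the C6–O bond is not broken.

Step 13
Reactants: 23 4β-hydroxy-4α-isopropyl-1β-methyl-5αH-bicyclo[5.3.0]dec-9-en-6α-yl 4-(triisopropylsilyloxy)benzoate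
Product: 25 4β,9ξ-dihydroxy-4α-isopropyl-1β-methyl-5αH-bicyclo[5.3.0]decan-6α-yl 4-(triisopropylsilyloxy)benzoate (C9 epimers), via C9 alkylborane 24 (not isolated)
Conditions: 9-BBN, THF, 60 °C; then 30% H2O2, 3 M NaOAc (aq), 0 °C → rt
Reagents that add atoms: hydrogen peroxide, OO
Why: Hydroboration with the bulky 9-BBN places boron on C9, the alkene carbon remote from quaternary C1, and acetate-buffered peroxide oxidation gives the C9 alcohol with the ester intact; borane should add anti to the C1 methyl (9α), but this is immaterial because C9 is oxidised next.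

Step 14
Reactants: 25 4β,9ξ-dihydroxy-4α-isopropyl-1β-methyl-5αH-bicyclo[5.3.0]decan-6α-yl 4-(triisopropylsilyloxy)benzoate
Product: 26 4β-hydroxy-4α-isopropyl-1β-methyl-9-oxo-5αH-bicyclo[5.3.0]decan-6α-yl 4-(triisopropylsilyloxy)benzoate
Conditions: Dess–Martin periodinane, CH2Cl2, rt
Reagents that add atoms: none
Why: Dess–Martin oxidation of the secondary alcohol gives the C9 ketone and cannot affect the tertiary hydroxyl, the ester or the aryl silyl ether.

Step 15
Reactants: 26 4β-hydroxy-4α-isopropyl-1β-methyl-9-oxo-5αH-bicyclo[5.3.0]decan-6α-yl 4-(triisopropylsilyloxy)benzoate; 27 Eschenmoser's salt (dimethylmethyleneiminium iodide)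
Product: 30 4β-hydroxy-4α-isopropyl-1β-methyl-8-methylene-9-oxo-5αH-bicyclo[5.3.0]decan-6α-yl 4-(triisopropylsilyloxy)benzoate, via Mannich base 28 (not isolated), via trimethylammonium iodide 29 (not isolated)
Conditions: LiN(iPr)2 (2.3 equiv), THF, −78 °C; Me2N=CH2 I (27), −78 → 0 °C; then MeI, MeOH, rt; then NaHCO3 (aq), CH2Cl2, rt
Reagents that add atoms: Eschenmoser's salt (27), C=[N+](C)C.[I-]
Why: Kinetic enolisation removes a proton from C8 rather than from C10, which is shielded by quaternary C1 (the first equivalent of base being taken up by the C4 hydroxyl), and Mannich reaction with Eschenmoser's salt, N-methylation and Hofmann-type elimination under bicarbonate give the α-methylene ketone, C8 becoming sp2.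

Step 16
Reactants: 30 4β-hydroxy-4α-isopropyl-1β-methyl-8-methylene-9-oxo-5αH-bicyclo[5.3.0]decan-6α-yl 4-(triisopropylsilyloxy)benzoate
Product: 31 4β,9β-dihydroxy-4α-isopropyl-1β-methyl-8-methylene-5αH-bicyclo[5.3.0]decan-6α-yl 4-(triisopropylsilyloxy)benzoate
Conditions: NaBH4, CeCl3·7H2O, MeOH, −78 °C
Reagents that add atoms: none
Why: Luche reduction delivers hydride 1,2 to the enone, and attack from the α face, anti to the pseudo-axial C1 methyl that stands 1,3 to C9, should give the 9β-allylic alcohol.

Step 17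
Reactants: 31 4β,9β-dihydroxy-4α-isopropyl-1β-methyl-8-methylene-5αH-bicyclo[5.3.0]decan-6α-yl 4-(triisopropylsilyloxy)benzoate
Product: 32 4β,9β-dihydroxy-4α-isopropyl-1β-methyl-8-methylene-5αH-bicyclo[5.3.0]decan-6α-yl 4-hydroxybenzoate (target)
Conditions: Bu4NF, AcOH, THF, 0 °C
Reagents that add atoms: none
Why: Fluoride-induced desilylation of the aryl silyl ether is fast because phenoxide is a good leaving group from silicon, and buffering with AcOH protects the benzoate ester and the allylic alcohol; no stereocentre is touched.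

Compound list
1 | (S)-terpinen-4-ol, (S)-1-isopropyl-4-methylcyclohex-3-en-1-ol | CC1=CC[C@](O)(C(C)C)CC1 | starting material
2 | (S)-triethyl[(1-isopropyl-4-methylcyclohex-3-en-1-yl)oxy]silane | CC1=CC[C@](O[Si](CC)(CC)CC)(C(C)C)CC1 | intermediate
3 | secondary ozonide of 2, 4-isopropyl-1-methyl-4-(triethylsilyloxy)-7,8,9-trioxabicyclo[4.2.1]nonane (carbinol carbon as in 2; bridgehead diastereomers; not isolated) | CC12CC[C@@](O[Si](CC)(CC)CC)(C(C)C)CC(OO1)O2 | intermediate
4 | (S)-3-isopropyl-6-oxo-3-(triethylsilyloxy)heptanal (not isolated) | O=CC[C@](O[Si](CC)(CC)CC)(C(C)C)CCC(C)=O | intermediate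
5 | (S)-5-isopropyl-7,7-dimethoxy-5-(triethylsilyloxy)heptan-2-one | COC(OC)C[C@](O[Si](CC)(CC)CC)(C(C)C)CCC(C)=O | intermediate
6 | diethyl (S)-5-isopropyl-7,7-dimethoxy-5-(triethylsilyloxy)hept-1-en-2-yl phosphate (not isolated) | COC(OC)C[C@](O[Si](CC)(CC)CC)(C(C)C)CCC(=C)OP(=O)(OCC)OCC | intermediate
7 | (S)-triethyl[(3-isopropyl-1,1-dimethoxyhept-6-yn-3-yl)oxy]silane | COC(OC)C[C@](O[Si](CC)(CC)CC)(C(C)C)CCC#C | intermediate
8 | trimethylaluminium (AlMe3) | C[Al](C)C | starting material
9 | vinyl bromide | C=CBr | starting material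
10 | dimethyl[(1E,5S)-5-isopropyl-7,7-dimethoxy-2-methyl-5-(triethylsilyloxy)hept-1-en-1-yl]alane (not isolated) | COC(OC)C[C@](O[Si](CC)(CC)CC)(C(C)C)CC/C(C)=C/[Al](C)C | intermediate
11 | (S,E)-triethyl[(3-isopropyl-1,1-dimethoxy-6-methylnona-6,8-dien-3-yl)oxy]silane | COC(OC)C[C@](O[Si](CC)(CC)CC)(C(C)C)CC/C(C)=C/C=C | intermediate
12 | (S,E)-3-isopropyl-6-methyl-3-(triethylsilyloxy)nona-6,8-dienal | O=CC[C@](O[Si](CC)(CC)CC)(C(C)C)CC/C(C)=C/C=C | intermediate
13 | chloroiodomethane | ClCI | starting material
14 | (4S,7E)-1-chloro-4-isopropyl-7-methyl-4-(triethylsilyloxy)deca-7,9-dien-2-ol (C2 epimers) | ClCC(O)C[C@](O[Si](CC)(CC)CC)(C(C)C)CC/C(C)=C/C=C | intermediate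
15 | (4S,7E)-1-chloro-4-isopropyl-7-methyl-4-(triethylsilyloxy)deca-7,9-dien-2-one | ClCC(=O)C[C@](O[Si](CC)(CC)CC)(C(C)C)CC/C(C)=C/C=C | intermediate
16 | Z-oxyallyl cation from 15 (zwitterion, lithium-coordinated in the medium; not isolated) | [CH2+]/C([O-])=C/[C@](O[Si](CC)(CC)CC)(C(C)C)CC/C(C)=C/C=C | intermediate
17 | 4α-isopropyl-1β-methyl-4β-(triethylsilyloxy)-5αH-bicyclo[5.3.0]dec-9-en-6-one (trans-fused) | C1CC(=O)[C@@H]2[C@](C)(CC[C@@]2(O[Si](CC)(CC)CC)C(C)C)C=C1 | intermediate
18 | 4β-hydroxy-4α-isopropyl-1β-methyl-5αH-bicyclo[5.3.0]dec-9-en-6-one | C1CC(=O)[C@@H]2[C@](C)(CC[C@@]2(O)C(C)C)C=C1 | intermediate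
19 | 4α-isopropyl-1β-methyl-5αH-bicyclo[5.3.0]dec-9-ene-4β,6α-diol | C1C[C@H](O)[C@@H]2[C@](C)(CC[C@@]2(O)C(C)C)C=C1 | intermediate
20 | 4-hydroxybenzoic acid | O=C(O)c1ccc(O)cc1 | starting material
21 | triisopropylsilyl 4-(triisopropylsilyloxy)benzoate (not isolated) | CC(C)[Si](C(C)C)(C(C)C)OC(=O)c1ccc(O[Si](C(C)C)(C(C)C)C(C)C)cc1 | intermediate
22 | 4-(triisopropylsilyloxy)benzoic acid | O=C(O)c1ccc(O[Si](C(C)C)(C(C)C)C(C)C)cc1 | intermediate
23 | 4β-hydroxy-4α-isopropyl-1β-methyl-5αH-bicyclo[5.3.0]dec-9-en-6α-yl 4-(triisopropylsilyloxy)benzoate | C1C[C@H](OC(=O)c3ccc(O[Si](C(C)C)(C(C)C)C(C)C)cc3)[C@@H]2[C@](C)(CC[C@@]2(O)C(C)C)C=C1 | intermediate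
24 | 9-(9-borabicyclo[3.3.1]nonan-9-yl) adduct of 23 (C9 epimers; not isolated) | C1C[C@H](OC(=O)c3ccc(O[Si](C(C)C)(C(C)C)C(C)C)cc3)[C@@H]2[C@](C)(CC[C@@]2(O)C(C)C)CC1B1C2CCCC1CCC2 | intermediate
25 | 4β,9ξ-dihydroxy-4α-isopropyl-1β-methyl-5αH-bicyclo[5.3.0]decan-6α-yl 4-(triisopropylsilyloxy)benzoate (C9 epimers) | C1C[C@H](OC(=O)c3ccc(O[Si](C(C)C)(C(C)C)C(C)C)cc3)[C@@H]2[C@](C)(CC[C@@]2(O)C(C)C)CC1O | intermediate
26 | 4β-hydroxy-4α-isopropyl-1β-methyl-9-oxo-5αH-bicyclo[5.3.0]decan-6α-yl 4-(triisopropylsilyloxy)benzoate | C1C[C@H](OC(=O)c3ccc(O[Si](C(C)C)(C(C)C)C(C)C)cc3)[C@@H]2[C@](C)(CC[C@@]2(O)C(C)C)CC1=O | intermediate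
27 | Eschenmoser's salt, dimethylmethyleneiminium iodide | C=[N+](C)C.[I-] | starting material
28 | 8-(dimethylaminomethyl) derivative of 26 (C8 epimers; not isolated) | CN(C)CC1C[C@H](OC(=O)c3ccc(O[Si](C(C)C)(C(C)C)C(C)C)cc3)[C@@H]2[C@](C)(CC[C@@]2(O)C(C)C)CC1=O | intermediate
29 | 8-(trimethylammoniomethyl) derivative of 26, iodide (not isolated) | C[N+](C)(C)CC1C[C@H](OC(=O)c3ccc(O[Si](C(C)C)(C(C)C)C(C)C)cc3)[C@@H]2[C@](C)(CC[C@@]2(O)C(C)C)CC1=O.[I-] | intermediate
30 | 4β-hydroxy-4α-isopropyl-1β-methyl-8-methylene-9-oxo-5αH-bicyclo[5.3.0]decan-6α-yl 4-(triisopropylsilyloxy)benzoate | C=C1C[C@H](OC(=O)c3ccc(O[Si](C(C)C)(C(C)C)C(C)C)cc3)[C@@H]2[C@](C)(CC[C@@]2(O)C(C)C)CC1=O | intermediate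
31 | 4β,9β-dihydroxy-4α-isopropyl-1β-methyl-8-methylene-5αH-bicyclo[5.3.0]decan-6α-yl 4-(triisopropylsilyloxy)benzoate | C=C1C[C@H](OC(=O)c3ccc(O[Si](C(C)C)(C(C)C)C(C)C)cc3)[C@@H]2[C@](C)(CC[C@@]2(O)C(C)C)C[C@H]1O | intermediate
32 | 4β,9β-dihydroxy-4α-isopropyl-1β-methyl-8-methylene-5αH-bicyclo[5.3.0]decan-6α-yl 4-hydroxybenzoate (CNP0164257.2) | C=C1C[C@H](OC(=O)c2ccc(O)cc2)[C@@H]2[C@](C)(CC[C@@]2(O)C(C)C)C[C@H]1O | target

Total step count: 17. Longest linear sequence: 16 steps (steps 1–10 and 12–17, from 1 to 32); step 11 is a one-step side branch.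

Steps most likely to fail

Step 8. The enolate at C5 may lose silanolate from C4 or close to a cyclopropanone (Favorskii pathway) before the primary chloride ionises. The short-lived cation may also be captured too slowly by the fully substituted diene terminus, so that stepwise closure to five-membered (3+2) products or a compact transition state (cis fusion) competes. The fallback sets out from aldehyde 12 and returns at cycloadduct 17, and uses a chlorine-stabilised cation that forms more easily and lives longer. Aldehyde 12 would be treated with LiCHCl2 (from CH2Cl2 and n-BuLi, THF, −100 °C) to give the dichloromethyl carbinol F1, which Dess–Martin periodinane would oxidise to the α,α-dichloroketone F2. With Et3N in CF3CH2OH, F2 should ionise to the 1-chloro-oxyallyl cation and undergo the same (4+3) closure to the 7-chloro cycloadduct F3. Zinc dust in AcOH would then remove the α-chlorine reductively and give 17.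

Step 10. Exchange of the hindered tertiary C4 hydroxyl onto boron may be slow, so that undirected hydride attack from the α face erodes the facial selectivity at C6. The fallback sets out from hydroxy ketone 18 and returns at diol 19, and binds the hydride source covalently to the C4 oxygen. Ketone 18 would be silylated with i-Pr2SiHCl (imidazole, DMAP, DMF) to the hydridosilyl ether F4. SnCl4-catalysed intramolecular hydrosilylation (CH2Cl2, −78 °C) would deliver hydride to the same β face of C6 and give the cyclic silylene F5, and HF·pyridine would release 19.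

Step 16. Hydride delivery to the exocyclic enone may show poor facial selectivity, or conjugate reduction may compete. The fallback sets out from Mannich base 28, which would be isolated instead of being quaternised, and returns at 31; it sets the carbinol before the alkene exists. Reduction of 28 with the bulky LiBH(s-Bu)3 (THF, −78 °C), which approaches anti to the C1 methyl, should give the 9β-amino alcohol F6. Oxidation of the amine with mCPBA would give the N-oxide F7, and Cope elimination on warming in toluene, for which C8–H is the only β-hydrogen, would form the exocyclic methylene and give 31 directly.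

Further compounds
F1 | step 8 | (4S,7E)-1,1-dichloro-4-isopropyl-7-methyl-4-(triethylsilyloxy)deca-7,9-dien-2-ol (C2 epimers) | ClC(Cl)C(O)C[C@](O[Si](CC)(CC)CC)(C(C)C)CC/C(C)=C/C=C
F2 | step 8 | (4S,7E)-1,1-dichloro-4-isopropyl-7-methyl-4-(triethylsilyloxy)deca-7,9-dien-2-one | ClC(Cl)C(=O)C[C@](O[Si](CC)(CC)CC)(C(C)C)CC/C(C)=C/C=C
F3 | step 8 | 7-chloro-4α-isopropyl-1β-methyl-4β-(triethylsilyloxy)-5αH-bicyclo[5.3.0]dec-9-en-6-one (C7 epimers) | C1C(Cl)C(=O)[C@@H]2[C@](C)(CC[C@@]2(O[Si](CC)(CC)CC)C(C)C)C=C1
F4 | step 10 | 4β-(diisopropylsilyloxy)-4α-isopropyl-1β-methyl-5αH-bicyclo[5.3.0]dec-9-en-6-one | C1CC(=O)[C@@H]2[C@](C)(CC[C@@]2(O[SiH](C(C)C)C(C)C)C(C)C)C=C1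
F5 | step 10 | 4β,6α-O-(diisopropylsilylene) derivative of diol 19 | C1C[C@H](O[Si]3(C(C)C)C(C)C)[C@@H]2[C@](C)(CC[C@@]2(O3)C(C)C)C=C1
F6 | step 16 | 8-(dimethylaminomethyl)-4β,9β-dihydroxy-4α-isopropyl-1β-methyl-5αH-bicyclo[5.3.0]decan-6α-yl 4-(triisopropylsilyloxy)benzoate (C8 epimers) | CN(C)CC1C[C@H](OC(=O)c3ccc(O[Si](C(C)C)(C(C)C)C(C)C)cc3)[C@@H]2[C@](C)(CC[C@@]2(O)C(C)C)C[C@H]1O
F7 | step 16 | N-oxide of F6 | C[N+](C)([O-])CC1C[C@H](OC(=O)c3ccc(O[Si](C(C)C)(C(C)C)C(C)C)cc3)[C@@H]2[C@](C)(CC[C@@]2(O)C(C)C)C[C@H]1O
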